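**Plan**

1. Numbering (target, used throughout): ring methine C1 (R), ring carbons C2–C14 with alkenes C3=C4, C7=C8 and C11=C12, carbinol carbon C15 (S) outside the ring.
2. Enabling feature: the hydroxyl oxygen, C15, C1, C2, C3 and C4 lie in a row that ends in the C3=C4 alkene, so these six atoms can be held as a 3,4-dihydro-2H-pyran whose C4–O bond leaves when a carbon group moves onto C4.
3. Cuts: C12–C13 (ring closure by B-alkyl Suzuki coupling), then C4–C5 together with C4–CH3 (cuprate 1,2-metallate shift on the C4-lithiated pyran, then methylation), then O–C4, C2–C3 and C1–C14 back to farnesol; the C5–C12 piece is cut at C8–C9 and C8–CH3 in the same way, with 2,3-dihydrofuran as template.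
4. Forward: farnesol → epoxy alcohol → vinyl diol → alkynol → dihydropyran; pent-3-yn-1-ol → chloroalkenyl iodide → C5–C12 iodide; pyran, iodide and iodomethane are joined to the open chain (the pyran ring opens), and the fourteen-membered ring is closed last.
5. Stereochemistry: C15 and C1 from the Sharpless epoxidation (L-(+)-tartrate) and SN2 opening at C1 with inversion; C3=C4 and C7=C8 from anti migration followed by retentive methylation; C11=C12 from syn hydrozirconation; the side-chain alkene is that of farnesol.

Key step: step 11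

**Route**

Step 1
Reactants: 1 (2E,6E)-farnesol
Product: 2 [(2S,3S)-3-[(3E)-4,8-dimethylnona-3,7-dien-1-yl]-3-methyloxiran-2-yl]methanol
Conditions: Ti(OiPr)4 (5 mol %), L-(+)-diethyl tartrate (6 mol %), t-BuOOH, 4 Å molecular sieves, CH2Cl2, −20 °C
Reagents that add atoms: tert-butyl hydroperoxide, CC(C)(C)OO
Why: Katsuki–Sharpless asymmetric epoxidation acts only on the allylic alcohol alkene, and with L-(+)-tartrate an E allylic alcohol should give the (2S,3S)-epoxide, which fixes C15 in its final configuration and C1 in the configuration that step 2 inverts.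

Step 2
Reactants: 2 epoxy alcohol; 3 vinylmagnesium bromide
Product: 4 (2R,3S,6E)-2-ethenyl-3,7,11-trimethyldodeca-6,10-diene-1,3-diol
Conditions: 3 (4 equiv), CuI (10 mol %), THF, −30 → 0 °C
Reagents that add atoms: none
Why: Copper-catalysed Grignard opening of a 2,3-epoxy alcohol, in which the fully substituted epoxide carbon (C15) is shielded, so the vinyl group should attack the secondary carbon (C1) in SN2 fashion with inversion and give the 1,3-diol with C1 as in the target and C15 untouched.

Step 3
Reactants: 4 diol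
Product: 6 (2R,3S,6E)-2-ethenyl-3,7,11-trimethyl-3-[(triethylsilyl)oxy]dodeca-6,10-dien-1-yl trifluoromethanesulfonate, via hydroxy triflate 5 (not isolated)
Conditions: Tf2O (1.05 equiv), 2,6-lutidine, CH2Cl2, −78 °C; then Et3SiOTf, −78 → −30 °C
Reagents that add atoms: trifluoromethanesulfonic anhydride, O=S(=O)(OS(=O)(=O)C(F)(F)F)C(F)(F)F; triethylsilyl trifluoromethanesulfonate, CC[Si](CC)(CC)OS(=O)(=O)C(F)(F)F
Why: Triflic anhydride at −78 °C sulfonylates the primary hydroxyl much faster than the tertiary one, and silylation of the tertiary hydroxyl in the same flask keeps its alkoxide from closing an oxetane onto the triflate in step 4.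

Step 4
Reactants: 6 silyloxy triflate; 7 ethynyltrimethylsilane
Product: 9 (4S,5S,8E)-4-ethenyl-5,9,13-trimethyl-5-[(triethylsilyl)oxy]-1-(trimethylsilyl)tetradeca-8,12-dien-1-yne, via lithium (trimethylsilyl)acetylide 8 (not isolated)
Conditions: 7, n-BuLi, THF, −78 °C; then 6, DMPU, −78 → −20 °C
Reagents that add atoms: none
Why: SN2 displacement of a primary triflate by a lithium acetylide in THF–DMPU is a standard C(sp3)–C(sp) bond formation that proceeds at low temperature even next to a branched carbon, and it forms C2–C3 without involving the C1 stereocentre.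

Step 5
Reactants: 9 bis-silylated alkyne
Product: 11 (4S,5S,8E)-4-ethenyl-5,9,13-trimethyltetradeca-8,12-dien-1-yn-5-ol, via terminal alkyne silyl ether 10 (not isolated)
Conditions: Bu4NF (3 equiv), THF, 0 °C → rt
Reagents that add atoms: none
Why: Fluoride cleaves the alkynyl C–Si bond first and then the tertiary triethylsilyl ether, leaving alkenes and stereocentres untouched.

Step 6
Reactants: 11 alkynol
Product: 12 (2S,3S)-2-[(3E)-4,8-dimethylnona-3,7-dien-1-yl]-3-ethenyl-2-methyl-3,4-dihydro-2H-pyran
Conditions: W(CO)6 (25 mol %), Et3N, THF, hν (350 nm), 60 °C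
Reagents that add atoms: none
Why: Tungsten-catalysed alkynol cycloisomerisation, in which photogenerated W(CO)5 turns the terminal alkyne into a tungsten vinylidene whose electrophilic carbon (C4) is attacked by the tertiary hydroxyl, so the ring should close in the 6-endo sense to the dihydropyran and not to the five-membered exo-methylene ether, with no stereocentre touched.

Step 7
Reactants: 13 pent-3-yn-1-ol
Product: 15 (3E)-4-chloropent-3-en-1-ol, via alkenylzirconocene chloride 14 (not isolated)
Conditions: Cp2Zr(H)Cl (2.5 equiv), THF, rt → 40 °C; then N-chlorosuccinimide, 0 °C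
Reagents that add atoms: N-chlorosuccinimide, O=C1CCC(=O)N1Cl
Why: Hydrozirconation is a syn addition, the first equivalent of Cp2Zr(H)Cl being spent on the hydroxyl while excess reagent equilibrates the alkenylzirconium to the isomer with zirconium on the less hindered methyl-bearing carbon (C12), and N-chlorosuccinimide cleaves the C–Zr bond with retention to the E alkenyl chloride.

Step 8
Reactants: 15 chloro alcohol
Product: 16 (2E)-2-chloro-5-iodopent-2-ene
Conditions: I2, PPh3, imidazole, CH2Cl2, 0 °C → rt
Reagents that add atoms: iodine, II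
Why: Appel-type iodination of a primary alcohol runs under near-neutral conditions that leave the alkenyl chloride untouched.

Step 9
Reactants: 16 chloro iodide; 17 2,3-dihydrofuran; 18 iodomethane
Product: 24 (3E,7E)-8-chloro-4-methylnona-3,7-dien-1-ol, via 5-lithio-2,3-dihydrofuran 19 (not isolated), via alkyllithium 20 (not isolated), via alkylcopper 21 (not isolated), via lithium cuprate 22 (not isolated), via alkenylcopper alkoxide 23 (not isolated)
Conditions: 17, t-BuLi, THF, −78 → 0 °C; separately 16, t-BuLi (2 equiv), Et2O–pentane, −78 °C, then CuBr·SMe2, Me2S–Et2O, −78 → −40 °C; combine at −78 °C, warm to 0 °C; then 18, DMPU, 0 °C → rt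
Reagents that add atoms: none
Why: This is the 1,2-metallate rearrangement of an α-alkoxyalkenyl cuprate in its best established form, on 5-lithio-2,3-dihydrofuran, where the alkyl group moves from copper to the oxygen-bearing alkene carbon anti to the C–O bond and the alkenylcopper is then methylated with retention, which should give the E alkene C7=C8 and also rehearses the key step on a simple ring.

Step 10
Reactants: 24 dienol
Product: 25 (2E,6E)-2-chloro-9-iodo-6-methylnona-2,6-diene
Conditions: I2, PPh3, imidazole, CH2Cl2, 0 °C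
Reagents that add atoms: iodine, II
Why: Appel-type iodination of the primary homoallylic alcohol proceeds without touching either alkene or the alkenyl chloride.

Step 11
Reactants: 12 dihydropyran; 25 C5–C12 iodide; 18 iodomethane
Product: 31 (6E,10S,11S,13E,17E,21E)-22-chloro-11-ethenyl-2,6,10,14,18-pentamethyltricosa-2,6,13,17,21-pentaen-10-ol, via lithiated dihydropyran 26 (not isolated), via alkyllithium 27 (not isolated), via alkylcopper 28 (not isolated), via lithium cuprate 29 (not isolated), via alkenylcopper alkoxide 30 (not isolated)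
Conditions: 12, t-BuLi, THF, −78 → 0 °C; separately 25, t-BuLi (2 equiv), Et2O–pentane, −78 °C, then CuBr·SMe2, Me2S–Et2O, −78 → −40 °C; combine at −78 °C, warm to rt; then 18, DMPU, 0 °C → rt
Reagents that add atoms: none
Why: t-BuLi removes the vinylic hydrogen at C4 next to the ring oxygen, and the alkenyllithium 26 adds to alkylcopper 28 to give the mixed lithium cuprate 29. On warming, the C5 alkyl group migrates from copper to C4 anti to the C4–O bond, the tertiary alkoxide leaves, the pyran opens and copper ends cis to C2 as the alkoxide-ligated alkenylcopper 30, which iodomethane alkylates at C4 with retention. The closest known reaction is the 1,2-metallate rearrangement of cuprates from lithiated dihydrofurans and dihydropyrans followed by alkylation, as in step 9; the only difference here is that the departing oxygen sits on a fully substituted carbon, which is remote from the migration terminus. No ring closes and no stereocentre forms, and C1 and C15 are spectators. The step needs the E geometry at C3=C4, which follows from the cis ring geometry of the enol ether, inversion at C4 in the migration and retention in the methylation. Chemoselectivity rests on the fast iodine–lithium exchange of the primary iodide at −78 °C, which should leave the alkenyl chloride, the vinyl group and the trisubstituted alkenes untouched.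

Step 12
Reactants: 31 open-chain chloro alcohol
Product: 33 colleterpenol [(2S,5E)-6,10-dimethyl-2-[(1R,3E,7E,11E)-4,8,12-trimethylcyclotetradeca-3,7,11-trien-1-yl]undeca-5,9-dien-2-ol], via B-alkyl-9-BBN borane 32 (not isolated)
Conditions: 9-BBN dimer (excess), THF, 0 °C → rt; then slow addition to Pd(OAc)2 (10 mol %), SPhos (20 mol %), aq K3PO4, THF, 65 °C, high dilution
Reagents that add atoms: none
Why: 9-BBN adds only to the monosubstituted alkene with boron at the terminal carbon C13, and B-alkyl Suzuki–Miyaura coupling of this borane with the alkenyl chloride on zerovalent palladium carrying SPhos, run at high dilution, should close the fourteen-membered ring at C12–C13 with retention of the E geometry at C11=C12.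

**Compound list**

1 | (2E,6E)-farnesol | CC(C)=CCC/C(C)=C/CC/C(C)=C/CO | starting material
2 | [(2S,3S)-3-[(3E)-4,8-dimethylnona-3,7-dien-1-yl]-3-methyloxiran-2-yl]methanol | CC(C)=CCC/C(C)=C/CC[C@]1(C)O[C@H]1CO | intermediate
3 | vinylmagnesium bromide | C=C[Mg]Br | starting material
4 | (2R,3S,6E)-2-ethenyl-3,7,11-trimethyldodeca-6,10-diene-1,3-diol | CC(C)=CCC/C(C)=C/CC[C@](C)(O)[C@H](C=C)CO | intermediate
5 | (2R,3S,6E)-2-ethenyl-3-hydroxy-3,7,11-trimethyldodeca-6,10-dien-1-yl trifluoromethanesulfonate (formed in the flask) | CC(C)=CCC/C(C)=C/CC[C@](C)(O)[C@H](C=C)COS(=O)(=O)C(F)(F)F | intermediate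
6 | (2R,3S,6E)-2-ethenyl-3,7,11-trimethyl-3-[(triethylsilyl)oxy]dodeca-6,10-dien-1-yl trifluoromethanesulfonate | CC(C)=CCC/C(C)=C/CC[C@](C)(O[Si](CC)(CC)CC)[C@H](C=C)COS(=O)(=O)C(F)(F)F | intermediate
7 | ethynyltrimethylsilane | C#C[Si](C)(C)C | starting material
8 | lithium (trimethylsilyl)acetylide (formed in the flask) | [Li]C#C[Si](C)(C)C | intermediate
9 | (4S,5S,8E)-4-ethenyl-5,9,13-trimethyl-5-[(triethylsilyl)oxy]-1-(trimethylsilyl)tetradeca-8,12-dien-1-yne | CC(C)=CCC/C(C)=C/CC[C@](C)(O[Si](CC)(CC)CC)[C@H](C=C)CC#C[Si](C)(C)C | intermediate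
10 | (4S,5S,8E)-4-ethenyl-5,9,13-trimethyl-5-[(triethylsilyl)oxy]tetradeca-8,12-dien-1-yne (formed in the flask) | CC(C)=CCC/C(C)=C/CC[C@](C)(O[Si](CC)(CC)CC)[C@H](C=C)CC#C | intermediate
11 | (4S,5S,8E)-4-ethenyl-5,9,13-trimethyltetradeca-8,12-dien-1-yn-5-ol | CC(C)=CCC/C(C)=C/CC[C@](C)(O)[C@H](C=C)CC#C | intermediate
12 | (2S,3S)-2-[(3E)-4,8-dimethylnona-3,7-dien-1-yl]-3-ethenyl-2-methyl-3,4-dihydro-2H-pyran | CC(C)=CCC/C(C)=C/CC[C@]1(C)OC=CC[C@H]1C=C | intermediate
13 | pent-3-yn-1-ol | CC#CCCO | starting material
14 | alkenylzirconocene chloride of the zirconocene alkoxide, Cp2Zr(Cl)OCH2CH2CH=C(CH3)Zr(Cl)Cp2, zirconium on the methyl-bearing carbon and trans to the CH2 group (formed in the flask) | Cl[Zr](C1C=CC=C1)(C1C=CC=C1)OCC/C=C(\C)[Zr](Cl)(C1C=CC=C1)C1C=CC=C1 | intermediate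
15 | (3E)-4-chloropent-3-en-1-ol | OCC/C=C(\C)Cl | intermediate
16 | (2E)-2-chloro-5-iodopent-2-ene | ICC/C=C(\C)Cl | intermediate
17 | 2,3-dihydrofuran | C1CC=CO1 | starting material
18 | iodomethane | CI | starting material
19 | 5-lithio-2,3-dihydrofuran (formed in the flask) | [Li]C1=CCCO1 | intermediate
20 | [(3E)-4-chloropent-3-en-1-yl]lithium (formed in the flask) | [Li]CC/C=C(\C)Cl | intermediate
21 | [(3E)-4-chloropent-3-en-1-yl]copper (formed in the flask) | [Cu]CC/C=C(\C)Cl | intermediate
22 | lithium [(3E)-4-chloropent-3-en-1-yl](4,5-dihydrofuran-2-yl)cuprate (formed in the flask) | [Li+].C1CC=C(O1)[Cu-]CC/C=C(\C)Cl | intermediate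
23 | lithium (3Z,7E)-8-chloro-4-cuprionona-3,7-dien-1-olate, copper on C4 cis to C2 (formed in the flask) | [Li]OCC/C=C(\[Cu])CC/C=C(\C)Cl | intermediate
24 | (3E,7E)-8-chloro-4-methylnona-3,7-dien-1-ol | OCC/C=C(\C)CC/C=C(\C)Cl | intermediate
25 | (2E,6E)-2-chloro-9-iodo-6-methylnona-2,6-diene | ICC/C=C(\C)CC/C=C(\C)Cl | intermediate
26 | 6-lithio derivative of 12, lithium on the enol ether carbon next to oxygen (C4 of the target) (formed in the flask) | CC(C)=CCC/C(C)=C/CC[C@]1(C)OC([Li])=CC[C@H]1C=C | intermediate
27 | [(3E,7E)-8-chloro-4-methylnona-3,7-dien-1-yl]lithium (formed in the flask) | [Li]CC/C=C(\C)CC/C=C(\C)Cl | intermediate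
28 | [(3E,7E)-8-chloro-4-methylnona-3,7-dien-1-yl]copper (formed in the flask) | [Cu]CC/C=C(\C)CC/C=C(\C)Cl | intermediate
29 | lithium cuprate from 26 and 28, copper bonded to C4 of the pyran and to C5 of the chain (formed in the flask) | [Li+].CC(C)=CCC/C(C)=C/CC[C@]1(C)OC([Cu-]CC/C=C(\C)CC/C=C(\C)Cl)=CC[C@H]1C=C | intermediate
30 | ring-opened alkenylcopper lithium alkoxide, copper on C4 cis to C2, lithium on the C15 oxygen (formed in the flask) | CC(C)=CCC/C(C)=C/CC[C@](C)(O[Li])[C@H](C=C)C/C=C(\[Cu])CC/C=C(\C)CC/C=C(\C)Cl | intermediate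
31 | (6E,10S,11S,13E,17E,21E)-22-chloro-11-ethenyl-2,6,10,14,18-pentamethyltricosa-2,6,13,17,21-pentaen-10-ol | CC(C)=CCC/C(C)=C/CC[C@](C)(O)[C@H](C=C)C/C=C(\C)CC/C=C(\C)CC/C=C(\C)Cl | intermediate
32 | B-alkyl-9-BBN borane: 31 with CH2CH2–B(9-borabicyclo[3.3.1]nonane) in place of the vinyl group, boron on C13 (formed in the flask) | CC(C)=CCC/C(C)=C/CC[C@](C)(O)[C@H](CCB1C2CCCC1CCC2)C/C=C(\C)CC/C=C(\C)CC/C=C(\C)Cl | intermediate
33 | colleterpenol, (2S,5E)-6,10-dimethyl-2-[(1R,3E,7E,11E)-4,8,12-trimethylcyclotetradeca-3,7,11-trien-1-yl]undeca-5,9-dien-2-ol | CC(C)=CCC/C(C)=C/CC[C@](C)(O)[C@H]1C/C=C(\C)CC/C=C(\C)CC/C=C(\C)CC1 | target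

**Step count and risks**

Total step count: 12. Longest linear sequence: 8 steps (steps 1–6, 11 and 12, from farnesol).

Steps most likely to fail:

Step 11. The shift of the C5 group out of the six-membered enol ether needs room temperature. There, β-hydride loss from the alkylcopper, incomplete migration or protonation of the alkenylcopper ahead of methylation may erode the three-component coupling. The fallback sets out from 25 and 6 and returns at 31. It makes the C2–C3 bond by Negishi coupling, with the C3=C4 alkene built beforehand by carboalumination. Iodide 25 is alkylated with lithium acetylide–ethylenediamine complex in DMSO to (5E,9E)-10-chloro-6-methylundeca-5,9-dien-1-yne F1. Zirconium-catalysed carboalumination (Me3Al, Cp2ZrCl2, CH2Cl2) places the methyl group on C4 and gives the alkenyl(dimethyl)alane F2, and iodine converts it into (1E,5E,9E)-10-chloro-1-iodo-2,6-dimethylundeca-1,5,9-triene F3. Triflate 6 is treated with NaI in acetone to give the primary iodide F4, and zinc insertion (Zn, LiCl, THF) gives the alkylzinc iodide F5. Pd(PPh3)4-catalysed coupling of F5 with F3 joins C2 to C3 with retention and should give the triethylsilyl ether of 31 F6, from which Bu4NF releases 31.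

Step 12. Intermolecular coupling to oligomers may outrun ring closure, or slow oxidative addition of the alkenyl chloride may leave the borane to be lost by protodeboronation. The fallback sets out from 31 and returns at 33. It closes the same bond with an alkylzinc under anhydrous conditions and with the carbinol protected. Et3SiOTf and 2,6-lutidine give the triethylsilyl ether of 31 F7. 9-BBN gives the B-alkyl borane F8, and NaOH with H2O2 oxidises it to the C13 primary alcohol F9. I2, PPh3 and imidazole give the primary iodide F10, and zinc insertion (Zn, LiCl, THF) gives the alkylzinc iodide F11. F11 is added slowly to Pd(OAc)2 and SPhos in THF at 60 °C, and intramolecular Negishi coupling should give the macrocyclic triethylsilyl ether F12, which Bu4NF converts into 33.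

Step 6. Addition of the hindered tertiary hydroxyl to the tungsten vinylidene may be slow, so that the metal carbene is diverted by the neighbouring vinyl group or the catalyst decays under irradiation. The fallback sets out from 11 and returns at 12. It makes the enol ether by dehydration of a lactol. Ruthenium-catalysed anti-Markovnikov hydration of the terminal alkyne ([CpRu(MeCN)3]PF6, 5,5'-bis(trifluoromethyl)-2,2'-bipyridine, aqueous NMP) should give the aldehyde as its ring tautomer, the lactol F13. MsCl and Et3N convert it into the anomeric methanesulfonate F14, which loses methanesulfonic acid on warming to give 12.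

Further compounds
F1 | step 11 | (5E,9E)-10-chloro-6-methylundeca-5,9-dien-1-yne | C#CCC/C=C(\C)CC/C=C(\C)Cl
F2 | step 11 | dimethyl[(1E,5E,9E)-10-chloro-2,6-dimethylundeca-1,5,9-trien-1-yl]alane | C[Al](C)/C=C(\C)CC/C=C(\C)CC/C=C(\C)Cl
F3 | step 11 | (1E,5E,9E)-10-chloro-1-iodo-2,6-dimethylundeca-1,5,9-triene | I/C=C(\C)CC/C=C(\C)CC/C=C(\C)Cl
F4 | step 11 | triethyl{[(3S,4S,7E)-3-(iodomethyl)-4,8,12-trimethyltrideca-1,7,11-trien-4-yl]oxy}silane | CC(C)=CCC/C(C)=C/CC[C@](C)(O[Si](CC)(CC)CC)[C@H](C=C)CI
F5 | step 11 | alkylzinc iodide from F4, ZnI in place of iodine | CC(C)=CCC/C(C)=C/CC[C@](C)(O[Si](CC)(CC)CC)[C@H](C=C)C[Zn]I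
F6 | step 11 | triethylsilyl ether of 31 | CC(C)=CCC/C(C)=C/CC[C@](C)(O[Si](CC)(CC)CC)[C@H](C=C)C/C=C(\C)CC/C=C(\C)CC/C=C(\C)Cl
F7 | step 12 | triethylsilyl ether of 31 | CC(C)=CCC/C(C)=C/CC[C@](C)(O[Si](CC)(CC)CC)[C@H](C=C)C/C=C(\C)CC/C=C(\C)CC/C=C(\C)Cl
F8 | step 12 | B-alkyl-9-BBN borane from F7, boron on C13 | CC(C)=CCC/C(C)=C/CC[C@](C)(O[Si](CC)(CC)CC)[C@H](CCB1C2CCCC1CCC2)C/C=C(\C)CC/C=C(\C)CC/C=C(\C)Cl
F9 | step 12 | C13 primary alcohol, F7 with CH2CH2OH in place of vinyl | CC(C)=CCC/C(C)=C/CC[C@](C)(O[Si](CC)(CC)CC)[C@H](CCO)C/C=C(\C)CC/C=C(\C)CC/C=C(\C)Cl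
F10 | step 12 | C13 primary iodide from F9 | CC(C)=CCC/C(C)=C/CC[C@](C)(O[Si](CC)(CC)CC)[C@H](CCI)C/C=C(\C)CC/C=C(\C)CC/C=C(\C)Cl
F11 | step 12 | alkylzinc iodide from F10 | CC(C)=CCC/C(C)=C/CC[C@](C)(O[Si](CC)(CC)CC)[C@H](CC[Zn]I)C/C=C(\C)CC/C=C(\C)CC/C=C(\C)Cl
F12 | step 12 | triethylsilyl ether of 33 | CC(C)=CCC/C(C)=C/CC[C@](C)(O[Si](CC)(CC)CC)[C@H]1C/C=C(\C)CC/C=C(\C)CC/C=C(\C)CC1
F13 | step 6 | (5S,6S)-6-[(3E)-4,8-dimethylnona-3,7-dien-1-yl]-5-ethenyl-6-methyloxan-2-ol, both anomers | CC(C)=CCC/C(C)=C/CC[C@]1(C)OC(O)CC[C@H]1C=C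
F14 | step 6 | methanesulfonate of F13 at the anomeric oxygen | CC(C)=CCC/C(C)=C/CC[C@]1(C)OC(OS(C)(=O)=O)CC[C@H]1C=C
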